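I have to choose between charging the partner at once with 0.00800 M of protic impurity (ash) and feeding it over 8.0 min with 0.0250 M of protic impurity (oak).

| flask | starting material | partner | protic impurity | initiator | remark | time |
|---|---|---|---|---|---|---|
| amber | 0.050 M | 0.090 M (fed, over 8.0 min) | 0.0057 M | 1.1 mM | run made earlier |  |
| blue | 0.050 M | 0.090 M (fed, over 8.0 min) | 0.016 M | 1.1 mM | run made earlier |  |
| ash | 0.050 M | 0.0900 M | 0.00800 M | 1.1 mM | everything together at the start | 8.0 min |
| oak | 0.050 M | 0.0900 M (fed, over 8.0 min) | 0.0250 M | 1.1 mM |  | 8.0 min |

| run | time / min | product / % | starting material / % |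
|---|---|---|---|
| amber | 0.667 | 1.0 | 93.2 |
| amber | 1.00 | 0 | 90.1 |
| amber | 2.00 | 6.6 | 80.4 |
| amber | 3.00 | 14.4 | 68.2 |
| amber | 5.00 | 36.4 | 43.2 |
| amber | 8.00 | 76.2 | 0 |
| blue | 0.500 | 1.9 | 94.5 |
| blue | 1.50 | 3.8 | 81.1 |
| blue | 3.00 | 14.8 | 59.9 |
| blue | 4.00 | 22.3 | 47.5 |
| blue | 6.00 | 48.4 | 21.1 |
| blue | 8.00 | 69.0 | 0.7 |

(readings scatter by 1 percentage point)

- the winner by amount of product, in percent of the starting material charged; "neither" if no more than 2 percentage points parts them (ash / oak / neither)
- how much product is there at the end, in percent of the starting material charged: ash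
- how much product is there at the end, in percent of the starting material charged: oak

- the numbers in the tables scatter with a standard deviation of 1 percentage point

I assume one partner per product. In the amber run, between 3.00 min and 5.00 min, product grows at 0.00550 M min⁻¹ while free partner averages 0.0323 M. Their ratio is my partner turnover constant, the product rate per unit of free [partner], a pseudo-first-order constant: 0.170 min⁻¹. The blue run, between 4.00 min and 6.00 min, reads 0.169 min⁻¹, though its [starting material] stands lower. So I let the rate ignore [starting material].

I reckon that starting material which does not become product is lost in proportion to the time it waits. Its waiting time is the area under its curve, as a fraction of the charge: 4.31 min in amber and 3.86 min in blue. The missing share per minute of waiting is 0.0552 min⁻¹ and 0.0784 min⁻¹. A straight line in [protic impurity] gives 0.0604 min⁻¹ for ash and 0.0987 min⁻¹ for oak. With blue's waiting time, oak ends near 61.9 %.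

In ash, the turnover constant puts the end of the starting material at 4.76 min, within the 8.0 min. A straight fall means 2.38 min of waiting and 85.6 % product. That straight fall is my weak link: the turnover constant has the rate sag as partner goes. Integrating the decay gives 2.06 min of waiting, so I commit to 87.5 % for ash.

The forecast gives 72 % (62 % to 79 %) for ash, below my figure, and 63 % (56 % to 68 %) for oak: “Ash should win.”

The flasks give 89.4 % in ash and 62.1 % in oak, so ash wins. At 8.00 min ash holds 5.34 % as dormant form. At 80.0 min the product in ash stands at 94.8 %. The turnover constant puts free partner in ash at 4.00 min at 50.7 % of its charge; the flask holds 52.3 %.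

    initiator → 2 initiating radical (k = 3.40 × 10⁻⁴ s⁻¹)
    starting material + initiating radical → capped initiator + first chain carrier (k = 2.00 × 10⁶ L mol⁻¹ s⁻¹)
    partner + first chain carrier → product + second chain carrier (k = 17000 L mol⁻¹ s⁻¹)
    starting material + second chain carrier → by-product + first chain carrier (k = 49000 L mol⁻¹ s⁻¹)
    2 first chain carrier → ended chains (k = 1.40 × 10⁷ L mol⁻¹ s⁻¹)
    starting material ⇌ dormant form (K = 0.650, k = 9.30 × 10⁻⁴ s⁻¹)
    starting material + protic impurity → quenched substrate (k = 0.0710 L mol⁻¹ s⁻¹)

Now a neighbour flask, like ash but with 0.20 M of starting material, so [partner] is the lower charge. The turnover constant leaves 25.7 % of the partner at 8.0 min, which means 33.5 % product. The computed neighbour flask holds 32.5 % product, 27.8 % partner and 43.7 % starting material.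

The earlier runs and the new flask were computed with constants of no real substance, noise included.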